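## Retrosynthetic overview

1. The target is the (2S)-flavanone (CIP at C2: O1 > C1' > C3 > H). The last step is removal of two MOM groups.
2. The 8-prenyl group comes from a 5-O-prenyl ether by a Eu(III)-catalysed para-Claisen–Cope shift (O5 → C6 → C8) on the intact flavanone. The prenyl ether therefore doubles as the 5-OH protecting group.
3. Key step: the C2–C1' bond and the C2 stereocentre are made together by Rh-catalysed asymmetric 1,4-addition of a B-ring arylboronic acid to a chromone. No chalcone and no oxa-Michael closure are used.
4. The B-ring boronic acid comes from 4-bromophenol MOM ether by a γ-selective ("reverse") prenyl Suzuki coupling, then MOM-directed ortho-lithiation/borylation.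
5. Ring order: no ring is built. The A/C chromone and the B-ring arene are purchased, and the C ring becomes the saturated, stereodefined pyranone in the coupling step.

Assumption: 5,7-dihydroxychromone (1), 1-bromo-4-(methoxymethoxy)benzene (6) and prenylboronic acid pinacol ester (7) are treated as catalogue chemicals.

## Route

**Step 1**
Reactants: 1, 5,7-dihydroxy-4H-chromen-4-one; 2, chloromethyl methyl ether (MOMCl)
Product: 3, 5-hydroxy-7-(methoxymethoxy)-4H-chromen-4-one
Conditions: MOMCl (1.1 equiv), i-Pr2NEt, CH2Cl2, 0 °C → rt
Reagents that add atoms: MOMCl, COCCl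
Why: Selective O-alkylation (Williamson-type acetalisation) of the free, more acidic 7-OH, because the 5-OH is locked in a hydrogen bond to the C4 carbonyl and does not react with an amine base.

**Step 2**
Reactants: 3; 4, prenyl bromide (1-bromo-3-methylbut-2-ene)
Product: 5, 7-(methoxymethoxy)-5-[(3-methylbut-2-en-1-yl)oxy]-4H-chromen-4-one
Conditions: prenyl bromide (1.5 equiv), K2CO3, DMF, 50 °C
Reagents that add atoms: prenyl bromide, CC(C)=CCBr
Why: Williamson etherification of the chelated 5-phenoxide, which is the only remaining OH and alkylates under carbonate/DMF with warming, giving the substrate for both the conjugate addition and the later Claisen–Cope shift.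

**Step 3**
Reactants: 6, 1-bromo-4-(methoxymethoxy)benzene; 7, 4,4,5,5-tetramethyl-2-(3-methylbut-2-en-1-yl)-1,3,2-dioxaborolane (prenyl-Bpin)
Product: 8, 1-(methoxymethoxy)-4-(2-methylbut-3-en-2-yl)benzene
Conditions: Pd G3 precatalyst of an electron-poor biaryl phosphine (JackiePhos type, 2 mol %), aq. K3PO4, MeCN, 70 °C
Reagents that add atoms: prenyl-Bpin, CC(C)=CCB1OC(C)(C)C(C)(C)O1
Why: Ligand-controlled γ-selective allyl–aryl Suzuki–Miyaura coupling, in which SE2' transmetalation places Pd on the tertiary carbon and fast reductive elimination outruns σ–π–σ isomerisation to give the 1,1-dimethylallyl arene; the ligand choice is reasoned from that mechanism and must be confirmed by a short screen.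

**Step 4**
Reactants: 8; 9, triisopropyl borate
Product: 10, [2-(methoxymethoxy)-5-(2-methylbut-3-en-2-yl)phenyl]boronic acid
Conditions: n-BuLi, TMEDA, Et2O, 0 °C; then B(Oi-Pr)3, −78 °C → rt; aq. NH4Cl
Reagents that add atoms: triisopropyl borate, CC(C)OB(OC(C)C)OC(C)C; water, O
Why: MOM-directed ortho-lithiation followed by borate quench and hydrolysis; the quaternary tert-allyl group has no allylic or benzylic hydrogens, so the position ortho to OMOM is the only acidic site.

**Step 5 (key step)**
Reactants: 5; 10 (2.5 equiv, added in portions)
Product: 11, (2S)-7-(methoxymethoxy)-2-[2-(methoxymethoxy)-5-(2-methylbut-3-en-2-yl)phenyl]-5-[(3-methylbut-2-en-1-yl)oxy]-2,3-dihydro-4H-chromen-4-one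
Conditions: [Rh(OH)(cod)]2 (2.5 mol %), (S)-MeO-F12-BIPHEP (5.5 mol %), CH2Cl2/H2O, 40 °C
Reagents that add atoms: none (water supplies only H at C3)
Why: Hayashi–Miyaura-type Rh-catalysed asymmetric 1,4-addition of an arylboronic acid to a chromone, in which the (S)-biaryl bisphosphine is expected to select the C2 face that gives (2S), by analogy with 2-cyclohexenone (where (S)-ligands give (S)-3-arylcyclohexanone and the chromone maps on with O1 in place of C4), and the Rh oxa-π-allyl is then protonated by water; the unactivated prenyl and tert-allyl alkenes should not insert.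

**Step 6**
Reactants: 11
Product: 12, (2S)-5-hydroxy-7-(methoxymethoxy)-2-[2-(methoxymethoxy)-5-(2-methylbut-3-en-2-yl)phenyl]-8-(3-methylbut-2-en-1-yl)-2,3-dihydro-4H-chromen-4-one
Conditions: Eu(fod)3 (10 mol %), NaHCO3, PhCl, 85 °C
Reagents that add atoms: none
Why: Lewis-acid-accelerated tandem aromatic Claisen/Cope rearrangement (O5 → C6 as 1,1-dimethylallyl dienone, then [3,3] to C8 as prenyl, then re-aromatisation to the chelated 5-OH), a known transformation of 5-O-prenyl flavanones and flavones that does not involve C2.

**Step 7**
Reactants: 12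
Product: 13, (2S)-5,7-dihydroxy-2-[2-hydroxy-5-(2-methylbut-3-en-2-yl)phenyl]-8-(3-methylbut-2-en-1-yl)-2,3-dihydro-4H-chromen-4-one (target)
Conditions: 3 M aq. HCl/MeOH (1:5), rt → 40 °C, stop at full conversion
Reagents that add atoms: none
Why: Acid-catalysed acetal cleavage of the two phenolic MOM ethers, under dilute conditions commonly used on prenylated flavonoids, which are too mild to protonate the alkenes or to open the flavanone ring and racemise C2.

## Compound list

1 | 5,7-dihydroxy-4H-chromen-4-one | O=c1ccoc2cc(O)cc(O)c12 | starting material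
2 | chloromethyl methyl ether | COCCl | starting material (reagent)
3 | 5-hydroxy-7-(methoxymethoxy)-4H-chromen-4-one | O=c1ccoc2cc(OCOC)cc(O)c12 | intermediate
4 | prenyl bromide | CC(C)=CCBr | starting material (reagent)
5 | 7-(methoxymethoxy)-5-(prenyloxy)-4H-chromen-4-one | O=c1ccoc2cc(OCOC)cc(OCC=C(C)C)c12 | intermediate
6 | 1-bromo-4-(methoxymethoxy)benzene | COCOc1ccc(Br)cc1 | starting material
7 | prenylboronic acid pinacol ester | CC(C)=CCB1OC(C)(C)C(C)(C)O1 | starting material
8 | 1-(methoxymethoxy)-4-(2-methylbut-3-en-2-yl)benzene | C=CC(C)(C)c1ccc(OCOC)cc1 | intermediate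
9 | triisopropyl borate | CC(C)OB(OC(C)C)OC(C)C | starting material (reagent)
10 | [2-(methoxymethoxy)-5-(2-methylbut-3-en-2-yl)phenyl]boronic acid | C=CC(C)(C)c1ccc(OCOC)c(B(O)O)c1 | intermediate
11 | (2S)-5-O-prenyl-7,2'-bis-O-MOM flavanone | C=CC(C)(C)c1ccc(OCOC)c([C@@H]2CC(=O)c3c(OCC=C(C)C)cc(OCOC)cc3O2)c1 | intermediate
12 | (2S)-5-hydroxy-8-prenyl-7,2'-bis-O-MOM flavanone | C=CC(C)(C)c1ccc(OCOC)c([C@@H]2CC(=O)c3c(O)cc(OCOC)c(CC=C(C)C)c3O2)c1 | intermediate
13 | (2S)-5,7-dihydroxy-2-[2-hydroxy-5-(2-methylbut-3-en-2-yl)phenyl]-8-(3-methylbut-2-en-1-yl)chroman-4-one | C=CC(C)(C)c1ccc(O)c([C@@H]2CC(=O)c3c(O)cc(O)c(CC=C(C)C)c3O2)c1 | target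

## Totals

Total steps: 7. Longest linear sequence: 5 (steps 1, 2, 5, 6, 7 or steps 3, 4, 5, 6, 7).

## Three steps most likely to fail

1. **Step 5.** An ortho-alkoxy arylboronic acid adding to an electron-rich 5,7-dialkoxychromone may give low conversion, protodeboronation or modest ee. The sense of induction rests on the cyclohexenone analogy and must be confirmed by CD and chiral HPLC; the (R)-ligand is the immediate correction if it is reversed. Fallback: form the O1–C2 bond instead. Make the (R)-β-hydroxy ketone ArA–CO–CH2–CH(OH)–ArB by a catalytic asymmetric Mukaiyama aldol of the A-ring acetophenone silyl enol ether with the B-ring aldehyde, then close the ring by intramolecular Mitsunobu etherification with inversion to (2S).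

2. **Step 6.** The rearrangement may stop at C6 (giving the 6-(1,1-dimethylallyl) isomer), and heating with a Lewis acid may erode ee at C2 through reversible ring opening. Fallback: reorder the route. Run the Claisen–Cope shift on achiral chromone 5, where isomers can be separated without stereochemical cost, protect the 5-OH as a MOM ether, and then carry the 8-prenylchromone through the asymmetric 1,4-addition.

3. **Step 3.** The γ/α (branched/linear) ratio depends entirely on the ligand, and linear prenyl arene may contaminate 8. Fallback: build the quaternary carbon by enolate chemistry. Pd-catalysed α-arylation of isobutyraldehyde with 6 gives ArC(CH3)2CHO, and Wittig methylenation (Ph3P=CH2) then gives 8 with no regiochemical ambiguity, at the cost of one extra step.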